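Time is the awkward variable here, so I remove it by dividing one rate by another and following X against E instead of against the clock.

| flask | E | J | remark | time |
|---|---|---|---|---|
| Friday's | 0.40 M | 1.2 equiv | the very flask that is asked about, followed so far |  |
| Tuesday's | 0.27 M | 1.2 equiv | run made earlier |  |
| flask | 0.40 M | 1.20 equiv |  | 1.5 h |

| run | time / min | Z / % | X / % | E / % | Q / % |
|---|---|---|---|---|---|
| Friday's | 2.50 | 0.1 | 5.9 | 93.7 | 0.4 |
| Friday's | 5.00 | 0.4 | 11.0 | 88.5 | 0.2 |
| Friday's | 8.00 | 0.5 | 16.4 | 83.2 | 0 |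
| Friday's | 10.0 | 0.3 | 18.6 | 80.0 | 0.1 |
| Friday's | 12.0 | 0.8 | 22.1 | 76.5 | 0 |
| Friday's | 15.0 | 1.4 | 25.7 | 72.1 | 0 |
| Tuesday's | 5.00 | 0 | 7.7 | 92.2 | 0 |
| Tuesday's | 8.00 | 0 | 12.1 | 88.0 | 0 |
| Tuesday's | 12.0 | 0.5 | 16.1 | 83.0 | 0 |
| Tuesday's | 20.0 | 2.2 | 24.2 | 75.6 | 0.2 |
| Tuesday's | 25.0 | 2.3 | 27.8 | 71.2 | 0 |
| Tuesday's | 40.0 | 3.4 | 35.4 | 61.1 | 0.2 |
| Tuesday's | 60.0 | 3.6 | 40.0 | 53.5 | 0.1 |

(each reading ± 0.5 percentage points)

1. the largest share of what was charged as E, at 1.5 h belongs to (X / Q / E / Z)
2. the largest share itself, whichever of these holds it, in percent of the E charged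

Let e and x be the fractions of the E charged. With E + J → D + X running on its own, each E lost is an X gained, so x = 1 − e. Now I add X + J → D + Z. Both forward rates carry J, so their quotient contains neither J nor time. Tuesday's last 3 readings of Z and Q, pooled, give the selectivity factor s, the forward rate of X to Z over that of E to X at equal shares of X and E: 0.304. Putting 1 − e for x inside the quotient, the part that has gone past X is s(e − 1 − ln e), and x is 1 − e minus that.

Then the rest. J → L takes J from both forward steps alike, so it slows the march along this path without entering the quotient, and Q counts within the part past X. Returns through D I cannot separate in these readings.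

The rule puts X level with E near 47.1 %. Friday's flask gets 2.22 times the concentration-times-time of Tuesday's last reading, where E stood at 53.5 %, so I expect E to fall past that level, though I do not reckon by how far.

The forecast says X at 50 %, with E at 46: "so X narrowly leads". We name the same leader; my own claim is X above the level point, which lies lower than the forecast's figure.

At 1.5 h the flask gives X at 50.5 %, with E at 40.0 %.

    J ⇌ L (K = 1.80, k = 0.250 h⁻¹)
    Z + J ⇌ D + Q (K = 1.80, k = 1.40 M⁻¹ h⁻¹)
    E + J ⇌ D + X (K = 4.90, k = 3.20 M⁻¹ h⁻¹)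
    X + J ⇌ D + Z (K = 0.500, k = 1.20 M⁻¹ h⁻¹)

At that E the rule gives X 50.4 %. The neighbouring flask with 0.720 equiv of J ends with E at 57.5 %, above the level point, and there the rule gives X 38.6 %. Its X stands at 38.5 %, and E holds most.

(All runs stem from a simulated flask with constants of no real substance.)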